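Sauriol A is a C2-symmetric (8R,8'R) 1,4-diaryl-2,3-dimethylbutane. Everything rests on disconnecting both C–CH3 bonds, C8–C9 and C8'–C9', after folding the C7–C8–C8'–C7' chain into a five-membered lactone ring through a temporary oxygen on benzylic C7 and a carbonyl at C7'. The precursor is the benzyl-protected (S)-5-aryl-2(5H)-furanone, whose only stereocentre is C7. In one operation a cuprate delivers methyl to C8 and iodomethane methylates the enolate at C8'; the key step exploits the rigid ring, whose C7 aryl group shields one face, so each methyl ends up trans to its ring neighbour. A second aryl ring then adds to the lactone carbonyl, and reduction erases both benzylic oxygens.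

Key step: step 4

Numbering: lignan numbering is used for the chain. C7 and C7' are the benzylic carbons, C8 and C8' the methine carbons, C9 and C9' the methyl carbons; C7 is the carbon that comes from the aldehyde of 1.

Assumption: in step 2 the (S)-BINOL-derived titanium catalyst is taken to deliver the acetylide to the Si face of the aryl aldehyde (4R alcohol). If a first run (Mosher ester analysis) shows the opposite sense, (R)-BINOL is used and nothing else changes.

Remark: the enantiomeric purity set in step 2 is to be checked at 7 and, where needed, raised by recrystallisation of 7 or 10.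

Step 1
Reactants: 1 3,4-dihydroxy-5-methoxybenzaldehyde
Product: 2 3,4-bis(benzyloxy)-5-methoxybenzaldehyde
Conditions: BnBr (2.4 equiv), K2CO3, DMF, 60 °C, N2
Reagents that add atoms: benzyl bromide, BrCc1ccccc1
Why: Williamson etherification: carbonate base turns both phenols of the catechol into phenoxides that displace bromide from benzyl bromide, the aldehyde is untouched, and benzyl is chosen because it survives the organometallic steps and leaves in the final hydrogenolysis.

Step 2
Reactants: 2 3,4-bis(benzyloxy)-5-methoxybenzaldehyde; 3 methyl propiolate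
Product: 5 methyl (4R)-4-[3,4-bis(benzyloxy)-5-methoxyphenyl]-4-hydroxybut-2-ynoate, via ethylzinc acetylide 4 (not isolated)
Conditions: 3, Et2Zn, HMPA, (S)-BINOL (40 mol%), CH2Cl2, rt; Ti(OiPr)4; then 2, rt; aq NH4Cl
Reagents that add atoms: none
Why: Asymmetric alkynylzinc addition to an aldehyde promoted by BINOL and Ti(OiPr)4: Et2Zn deprotonates 3 to acetylide 4, which adds to the aldehyde held on the chiral titanium BINOLate from the exposed Si face and so sets C7 as the 4R carbinol, while the ester, the benzyl ethers and the methoxy group are inert.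

Step 3
Reactants: 5 methyl (4R)-4-[3,4-bis(benzyloxy)-5-methoxyphenyl]-4-hydroxybut-2-ynoate
Product: 7 (5S)-5-[3,4-bis(benzyloxy)-5-methoxyphenyl]furan-2(5H)-one, via Z-hydroxy enoate 6 (not isolated)
Conditions: H2 (1 atm), Pd/CaCO3 poisoned with Pb(OAc)2, quinoline, EtOAc, rt; filter; PPTS (cat.), CH2Cl2, rt to 40 °C
Reagents that add atoms: none
Why: Lindlar semi-hydrogenation followed by acid-catalysed lactonisation: syn delivery of H2 on the lead-poisoned Pd surface stops at Z-enoate 6, whose hydroxyl then attacks the cis ester carbonyl (5-exo-trig, loss of methanol) to close the butenolide without breaking the C7–O bond, so the configuration is kept (the descriptor changes to 5S only through ranking), and the weak acid avoids ionisation of the electron-rich benzylic position.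

Step 4
Reactants: 7 (5S)-5-[3,4-bis(benzyloxy)-5-methoxyphenyl]furan-2(5H)-one; 8 iodomethane
Product: 10 (3S,4S,5S)-5-[3,4-bis(benzyloxy)-5-methoxyphenyl]-3,4-dimethyldihydrofuran-2(3H)-one (all-trans), via lithium enolate 9 (not isolated)
Conditions: CuI, MeLi (2 equiv per Cu), Et2O, 0 °C; 7, THF, −78 °C; then DMPU, 8 (excess), −78 → −20 °C; aq NH4Cl/NH3
Reagents that add atoms: lithium dimethylcuprate, [Li+].C[Cu-]C; iodomethane (8), CI
Why: The cuprate forms a d–π* complex on the face of the C8=C8' double bond opposite the C7 aryl group, oxidative addition gives a β-cuprio enolate of trivalent copper, and reductive elimination places the C8 methyl trans to the aryl group, leaving lithium enolate 9. This flat enolate is then C-alkylated by iodomethane in an SN2 step on the face opposite the adjacent C8 methyl, so the C8' methyl ends up trans to it and the lactone is all-trans (3S,4S,5S). The closest known reaction type is the anti-selective conjugate addition of lithium dialkylcuprates to γ-substituted butenolides with trapping of the enolate by an alkyl halide (tandem conjugate addition–enolate alkylation). No ring is closed; the existing five-membered ring only serves as the template. C8 is controlled by the C7 stereocentre and C8' by the newly formed C8 centre, two successive 1,2-trans inductions that the rigid, nearly planar ring enforces. The step needs 1,4- rather than 1,2-addition and must not expel the allylic C7–O bond: the soft cuprate secures the first, the ring secures the second by holding the C7–O bond in the nodal plane of the enoate π system, and DMPU with excess iodomethane at low temperature favours C-methylation over proton exchange and double methylation.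

Step 5
Reactants: 11 5-bromo-2-hydroxy-3-methoxybenzaldehyde
Product: 13 5-bromo-3-methoxybenzene-1,2-diol, via aryl formate 12 (not isolated)
Conditions: H2O2 (30% aq), NaOH (aq), THF, 0 °C → rt, N2; then HCl (aq)
Reagents that add atoms: hydrogen peroxide, OO
Why: Dakin oxidation: hydroperoxide adds to the aldehyde ortho to the phenoxide, the aryl group migrates to oxygen to give formate 12, and hydroxide cleaves this ester to the catechol, with bromide and methoxy untouched.

Step 6
Reactants: 13 5-bromo-3-methoxybenzene-1,2-diol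
Product: 14 1,2-bis(benzyloxy)-5-bromo-3-methoxybenzene
Conditions: BnBr (2.4 equiv), K2CO3, DMF, 60 °C, N2
Reagents that add atoms: benzyl bromide, BrCc1ccccc1
Why: Williamson etherification as in step 1, which equips the second ring with the same benzyl ethers and leaves the aryl bromide for metalation.

Step 7
Reactants: 14 1,2-bis(benzyloxy)-5-bromo-3-methoxybenzene; 10 (3S,4S,5S)-5-[3,4-bis(benzyloxy)-5-methoxyphenyl]-3,4-dimethyldihydrofuran-2(3H)-one
Product: 16 (2S,3S,4S)-1,4-bis[3,4-bis(benzyloxy)-5-methoxyphenyl]-4-hydroxy-2,3-dimethylbutan-1-one, via aryllithium 15 (not isolated)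
Conditions: 14, n-BuLi (1.0 equiv to 14), THF, −78 °C; then 10, THF, −78 °C; aq NH4Cl at −78 °C
Reagents that add atoms: none
Why: Bromine–lithium exchange followed by acyl addition of an aryllithium to a lactone: at −78 °C the lithium hemiketal alkoxide does not collapse, so only one aryl group adds and the cold quench releases the γ-hydroxy ketone (in equilibrium with its ring form 17) before the C8' centre next to the new ketone can epimerise.

Step 8
Reactants: 16 (2S,3S,4S)-1,4-bis[3,4-bis(benzyloxy)-5-methoxyphenyl]-4-hydroxy-2,3-dimethylbutan-1-one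
Product: 18 (3S,4S,5S)-2,5-bis[3,4-bis(benzyloxy)-5-methoxyphenyl]-3,4-dimethyltetrahydrofuran (either epimer at C2), via cyclic hemiketal 17 (not isolated)
Conditions: Et3SiH, BF3·OEt2, CH2Cl2, −78 °C; aq NaHCO3
Reagents that add atoms: none
Why: Ionic hydrogenation of a cyclic hemiketal (reductive deoxygenation): BF3 ionises 17 to an aryl-stabilised oxocarbenium ion that takes hydride from Et3SiH faster than it can lose the C8' proton, so C8 and C8' are untouched, and the new C7' centre may form as either epimer because C7' becomes CH2 in step 9.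

Step 9
Reactants: 18 (3S,4S,5S)-2,5-bis[3,4-bis(benzyloxy)-5-methoxyphenyl]-3,4-dimethyltetrahydrofuran
Product: 19 sauriol A, 5,5'-[(2R,3R)-2,3-dimethylbutane-1,4-diyl]bis(3-methoxybenzene-1,2-diol)
Conditions: H2 (4 atm), Pd/C, AcOH–EtOAc, HClO4 (cat.), rt; work-up under N2
Reagents that add atoms: none
Why: Catalytic hydrogenolysis: Pd/C under H2 removes the four O-benzyl groups and, helped by the acid, cleaves both benzylic C–O bonds of the ring (C7–O and C7'–O) to CH2 groups, while C8 and C8' are neither benzylic nor next to a carbonyl any more and keep the (8R,8'R) configuration.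

Compound list
1 | 3,4-dihydroxy-5-methoxybenzaldehyde | COc1cc(C=O)cc(O)c1O | starting material
2 | 3,4-bis(benzyloxy)-5-methoxybenzaldehyde | COc1cc(C=O)cc(OCc2ccccc2)c1OCc1ccccc1 | intermediate
3 | methyl propiolate | C#CC(=O)OC | starting material
4 | ethyl(3-methoxy-3-oxoprop-1-yn-1-yl)zinc (ethylzinc acetylide of 3) | CC[Zn]C#CC(=O)OC | intermediate
5 | methyl (4R)-4-[3,4-bis(benzyloxy)-5-methoxyphenyl]-4-hydroxybut-2-ynoate | O[C@H](c1cc(OC)c(OCc2ccccc2)c(OCc2ccccc2)c1)C#CC(=O)OC | intermediate
6 | methyl (2Z,4S)-4-[3,4-bis(benzyloxy)-5-methoxyphenyl]-4-hydroxybut-2-enoate | O[C@H](c1cc(OC)c(OCc2ccccc2)c(OCc2ccccc2)c1)/C=C\C(=O)OC | intermediate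
7 | (5S)-5-[3,4-bis(benzyloxy)-5-methoxyphenyl]furan-2(5H)-one | O1[C@H](c2cc(OC)c(OCc3ccccc3)c(OCc4ccccc4)c2)C=CC1=O | intermediate
8 | iodomethane | CI | starting material
9 | lithium (4S,5S)-5-[3,4-bis(benzyloxy)-5-methoxyphenyl]-4-methyl-4,5-dihydrofuran-2-olate (methyl trans to aryl) | O1[C@H](c2cc(OC)c(OCc3ccccc3)c(OCc4ccccc4)c2)[C@@H](C)C=C1[O-].[Li+] | intermediate
10 | (3S,4S,5S)-5-[3,4-bis(benzyloxy)-5-methoxyphenyl]-3,4-dimethyldihydrofuran-2(3H)-one (all-trans) | O1[C@H](c2cc(OC)c(OCc3ccccc3)c(OCc4ccccc4)c2)[C@@H](C)[C@H](C)C1=O | intermediate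
11 | 5-bromo-2-hydroxy-3-methoxybenzaldehyde | COc1cc(Br)cc(C=O)c1O | starting material
12 | 5-bromo-2-hydroxy-3-methoxyphenyl formate | COc1cc(Br)cc(OC=O)c1O | intermediate
13 | 5-bromo-3-methoxybenzene-1,2-diol | COc1cc(Br)cc(O)c1O | intermediate
14 | 1,2-bis(benzyloxy)-5-bromo-3-methoxybenzene | COc1cc(Br)cc(OCc2ccccc2)c1OCc1ccccc1 | intermediate
15 | [3,4-bis(benzyloxy)-5-methoxyphenyl]lithium | [Li]c1cc(OC)c(OCc2ccccc2)c(OCc2ccccc2)c1 | intermediate
16 | (2S,3S,4S)-1,4-bis[3,4-bis(benzyloxy)-5-methoxyphenyl]-4-hydroxy-2,3-dimethylbutan-1-one | O[C@H](c1cc(OC)c(OCc2ccccc2)c(OCc2ccccc2)c1)[C@@H](C)[C@H](C)C(=O)c1cc(OC)c(OCc2ccccc2)c(OCc2ccccc2)c1 | intermediate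
17 | (3S,4S,5S)-2,5-bis[3,4-bis(benzyloxy)-5-methoxyphenyl]-3,4-dimethyltetrahydrofuran-2-ol (ring form of 16, either anomer) | O1[C@H](c2cc(OC)c(OCc3ccccc3)c(OCc3ccccc3)c2)[C@@H](C)[C@H](C)C1(O)c1cc(OC)c(OCc2ccccc2)c(OCc2ccccc2)c1 | intermediate
18 | (3S,4S,5S)-2,5-bis[3,4-bis(benzyloxy)-5-methoxyphenyl]-3,4-dimethyltetrahydrofuran (either epimer at C2) | O1[C@H](c2cc(OC)c(OCc3ccccc3)c(OCc3ccccc3)c2)[C@@H](C)[C@H](C)C1c1cc(OC)c(OCc2ccccc2)c(OCc2ccccc2)c1 | intermediate
19 | sauriol A, 5,5'-[(2R,3R)-2,3-dimethylbutane-1,4-diyl]bis(3-methoxybenzene-1,2-diol) | COc1cc(C[C@@H](C)[C@H](C)Cc2cc(O)c(O)c(OC)c2)cc(O)c1O | target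

Total step count: 9. Longest linear sequence: 7 steps (steps 1, 2, 3, 4, 7, 8 and 9, from 1 to 19); steps 5 and 6 make the aryl bromide side branch.

Steps most likely to fail

1. Step 4. The copper/lithium enolate may be protonated or may exchange protons with product before it is methylated, giving incomplete or double methylation, and the facial selectivity of the alkylation may be eroded. Fallback: the two bond formations are separated. From 7, Me2CuLi with Me3SiCl in THF at −78 °C and an acidic work-up should give the trans-4-methyl lactone (4S,5S)-5-[3,4-bis(benzyloxy)-5-methoxyphenyl]-4-methyldihydrofuran-2(3H)-one F1. Its enolate, made with LiN(SiMe3)2 in THF at −78 °C, is methylated with iodomethane trans to the C8 methyl, and any 3,4-cis isomer is equilibrated to the more stable trans lactone with DBU. The sequence comes back to the route at 10.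

2. Step 2. The electron-rich, hindered aldehyde may react slowly, so that ethyl transfer and uncatalysed addition compete and the enantioselectivity is poor. Fallback: C7 is set by ketone reduction instead (aryl = 3,4-bis(benzyloxy)-5-methoxyphenyl throughout).
- From 2, a Stetter reaction with methyl acrylate (3-benzyl-5-(2-hydroxyethyl)-4-methylthiazolium chloride, Et3N, EtOH, reflux) should give the keto ester methyl 4-aryl-4-oxobutanoate F2.
- Noyori transfer hydrogenation with RuCl[(S,S)-TsDPEN](p-cymene) and HCO2H/Et3N should give the hydroxy ester methyl (4S)-4-aryl-4-hydroxybutanoate F3, which is lactonised with PPTS in toluene to the saturated lactone (5S)-5-aryldihydrofuran-2(3H)-one F4.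
- LiN(iPr)2 and then PhSeBr in THF at −78 °C give the selenide (5S)-5-aryl-3-(phenylselanyl)dihydrofuran-2(3H)-one F5.
- H2O2 in CH2Cl2 at 0 °C oxidises it to the selenoxide (5S)-5-aryl-3-(phenylseleninyl)dihydrofuran-2(3H)-one F6, whose syn elimination towards C4 gives the butenolide. The route is rejoined at 7.

3. Step 9. Cleavage of the two ring C–O bonds may be incomplete, or the acid may ionise C7/C7' and lead to Friedel–Crafts closure onto the other ring or to elimination, which would erode C8/C8'. Fallback: the benzylic oxygens are removed as esters without acid. From 16, NaBH4 in MeOH/THF at 0 °C should give the diol (1S,2S,3S)-1,4-bis[3,4-bis(benzyloxy)-5-methoxyphenyl]-2,3-dimethylbutane-1,4-diol F7 (either epimer at C4). Ac2O, DMAP and pyridine give the diacetate (1S,2S,3S)-1,4-bis[3,4-bis(benzyloxy)-5-methoxyphenyl]-2,3-dimethylbutane-1,4-diyl diacetate F8. H2 over Pd/C in EtOAc/EtOH at rt then cleaves both benzylic acetates and the four benzyl ethers, arriving directly at 19.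

Further compounds
F1 | step 4 | (4S,5S)-5-[3,4-bis(benzyloxy)-5-methoxyphenyl]-4-methyldihydrofuran-2(3H)-one | O1[C@H](c2cc(OC)c(OCc3ccccc3)c(OCc4ccccc4)c2)[C@@H](C)CC1=O
F2 | step 2 | methyl 4-[3,4-bis(benzyloxy)-5-methoxyphenyl]-4-oxobutanoate | COC(=O)CCC(=O)c1cc(OC)c(OCc2ccccc2)c(OCc2ccccc2)c1
F3 | step 2 | methyl (4S)-4-[3,4-bis(benzyloxy)-5-methoxyphenyl]-4-hydroxybutanoate | O[C@H](c1cc(OC)c(OCc2ccccc2)c(OCc2ccccc2)c1)CCC(=O)OC
F4 | step 2 | (5S)-5-[3,4-bis(benzyloxy)-5-methoxyphenyl]dihydrofuran-2(3H)-one | O1[C@H](c2cc(OC)c(OCc3ccccc3)c(OCc4ccccc4)c2)CCC1=O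
F5 | step 2 | (5S)-5-[3,4-bis(benzyloxy)-5-methoxyphenyl]-3-(phenylselanyl)dihydrofuran-2(3H)-one (either epimer at C3) | O1[C@H](c2cc(OC)c(OCc3ccccc3)c(OCc4ccccc4)c2)CC([Se]c5ccccc5)C1=O
F6 | step 2 | (5S)-5-[3,4-bis(benzyloxy)-5-methoxyphenyl]-3-(phenylseleninyl)dihydrofuran-2(3H)-one | O1[C@H](c2cc(OC)c(OCc3ccccc3)c(OCc4ccccc4)c2)CC([Se](=O)c5ccccc5)C1=O
F7 | step 9 | (1S,2S,3S)-1,4-bis[3,4-bis(benzyloxy)-5-methoxyphenyl]-2,3-dimethylbutane-1,4-diol (either epimer at C4) | O[C@H](c1cc(OC)c(OCc2ccccc2)c(OCc2ccccc2)c1)[C@@H](C)[C@H](C)C(O)c1cc(OC)c(OCc2ccccc2)c(OCc2ccccc2)c1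
F8 | step 9 | (1S,2S,3S)-1,4-bis[3,4-bis(benzyloxy)-5-methoxyphenyl]-2,3-dimethylbutane-1,4-diyl diacetate (either epimer at C4) | CC(=O)O[C@H](c1cc(OC)c(OCc2ccccc2)c(OCc2ccccc2)c1)[C@@H](C)[C@H](C)C(OC(C)=O)c1cc(OC)c(OCc2ccccc2)c(OCc2ccccc2)c1
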